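**Strategy.** The trans-3,5-dimethyl-1,2-dioxolane core hides a C2 axis through C4 and the O–O bond: C3 and C5 each carry CH3 and a two-carbon arm (CH2CO2H at C3; C1′–C2′ of the C16 chain at C5). Both C–O bonds are therefore made from one C2-symmetric precursor, (R,R)-bis(2-methyloxetan-2-yl)methane. H2O2 opens one oxetane with inversion; the new tertiary hydroperoxide then opens the second oxetane 5-exo-tet, again with inversion, closing the ring at the O–C3 bond and setting both quaternary centres. The resulting C2-symmetric bis(2-hydroxyethyl)dioxolane is differentiated once; one arm is extended by Wittig/diimide and Julia–Kocienski steps to the (E,E,E)-triene chain, the other is oxidised to the acid.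

Key step: step 5

Remark on the chemistry: in step 4 the (S)-binaphtholate antipode of the lanthanum–lithium catalyst is assumed, by analogy with simple alkyl methyl ketones, to give the 2S epoxide (hence the 2R oxetane); if the sense is opposite, the (R) antipode is used.

Locants: C3 (acid arm), C4, C5 (chain) are ring atoms; C1′–C16′ are side-chain atoms counted from the ring.

**Step 1**
Reactants: 1 (R)-mevalonolactone
Product: 2 (3R)-3,5-dihydroxy-N-methoxy-N,3-dimethylpentanamide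
Conditions: MeNH(OMe)·HCl, AlMe3, CH2Cl2, 0 °C to rt; aq. potassium sodium tartrate work-up
Reagents that add atoms: N,O-dimethylhydroxylamine hydrochloride, CNOC.Cl
Why: Aluminium-amide aminolysis of the δ-lactone (Weinreb amide formation) frees the primary hydroxyl for oxetane closure and does not touch the tertiary carbinol centre, which stays R.

**Step 2**
Reactants: 2 (3R)-3,5-dihydroxy-N-methoxy-N,3-dimethylpentanamide
Product: 4 N-methoxy-N-methyl-2-[(2R)-2-methyloxetan-2-yl]acetamide, via primary monotosylate 3 (not isolated)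
Conditions: KOtBu (1 equiv), TsCl (1 equiv), THF, −10 °C; then KOtBu (1.2 equiv), 0 °C to rt
Reagents that add atoms: none
Why: Selective sulfonylation of the primary alkoxide followed by 4-exo-tet Williamson closure by the tertiary alkoxide forms only the O–CH2 bond, so the carbinol carbon keeps its configuration.

**Step 3**
Reactants: 4 N-methoxy-N-methyl-2-[(2R)-2-methyloxetan-2-yl]acetamide
Product: 5 1-[(2R)-2-methyloxetan-2-yl]propan-2-one
Conditions: MeMgBr, THF, −20 to 0 °C; sat. aq. NH4Cl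
Reagents that add atoms: methylmagnesium bromide, C[Mg]Br
Why: Weinreb ketone synthesis, in which the magnesium chelate stops the addition at the methyl ketone and the oxetane is not involved.

**Step 4**
Reactants: 5 1-[(2R)-2-methyloxetan-2-yl]propan-2-one
Product: 7 (2R,2′R)-2,2′-methylenebis(2-methyloxetane), via epoxy oxetane 6 (not isolated)
Conditions: Me3S(O)I, NaH, THF (ylide, 1.2 equiv); LaLi3[(S)-binaphtholate]3 (cat.), (2,4,6-(MeO)3C6H2)3P=O (cat.), 5 Å MS, THF, rt; then further ylide (1.2 equiv) and catalyst, 45 °C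
Reagents that add atoms: dimethylsulfoxonium methylide (from trimethylsulfoxonium iodide and NaH), C[S+](C)(=O)[CH2-]
Why: Catalytic asymmetric Corey–Chaykovsky epoxidation of the methyl ketone, in which the chiral lanthanum–lithium binaphtholate controls the face of ylide addition (catalyst control), is followed by ylide ring expansion of the epoxide at its CH2 (4-exo-tet closure with loss of DMSO), which retains the new quaternary centre.

**Step 5**
Reactants: 7 (2R,2′R)-2,2′-methylenebis(2-methyloxetane); 8 hydrogen peroxide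
Product: 10 2,2′-[(3S,5S)-3,5-dimethyl-1,2-dioxolane-3,5-diyl]di(ethan-1-ol), via hydroperoxy oxetane alcohol 9 (not isolated)
Conditions: anhydrous H2O2 in Et2O (2–3 equiv), TMSOTf (cat.), Et2O, high dilution, −78 to 0 °C
Reagents that add atoms: none
Why: TMSOTf activates an oxetane oxygen and H2O2 attacks the tertiary carbon from the rear to give hydroperoxy alcohol 9 (first C–O bond, inversion); the terminal oxygen of its OOH group then attacks the quaternary carbon of the second activated oxetane, the future C3, and the dioxolane closes by this O–C3 bond while the oxetane oxygen leaves as the hydroxyl of the new 2-hydroxyethyl arm. The closest known reaction types are the Lewis-acid-promoted perhydrolysis of enantioenriched 2-alkyl-2-methyloxetanes, which goes with inversion, and the intramolecular hydroperoxide–oxetane cyclisation to 3-(2-hydroxyethyl)-1,2-dioxolanes; here the two are run in sequence in one flask. The ring closure is 5-exo-tet. Both stereocentres are set stereospecifically by the substrate: each R oxetane carbon is inverted, so R,R-7 can give only the trans, C2-symmetric S,S-diol, and because the two oxetanes of 7 are homotopic it does not matter which one reacts first. The step needs chemoselectivity for OOH over the liberated primary OH (6-exo closure to a tetrahydropyran) and over a second intermolecular perhydrolysis, and an SN2-like rather than ionised opening. The higher nucleophilicity of the peroxy oxygen, the kinetic preference for the five-membered ring, high dilution with only a small excess of H2O2, and low temperature in ether should secure these.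

**Step 6**
Reactants: 10 2,2′-[(3S,5S)-3,5-dimethyl-1,2-dioxolane-3,5-diyl]di(ethan-1-ol)
Product: 11 2-[(3S,5S)-5-(2-{[tert-butyl(dimethyl)silyl]oxy}ethyl)-3,5-dimethyl-1,2-dioxolan-3-yl]ethan-1-ol
Conditions: NaH (1 equiv), THF, 0 °C; TBSCl (1 equiv), 0 °C to rt
Reagents that add atoms: tert-butyldimethylsilyl chloride, CC(C)(C)[Si](C)(C)Cl
Why: Monosilylation through the monosodium alkoxide; the two hydroxyls of the C2-symmetric diol are homotopic, so only one monoether can form and unreacted diol is recycled.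

**Step 7**
Reactants: 11 2-[(3S,5S)-5-(2-{[tert-butyl(dimethyl)silyl]oxy}ethyl)-3,5-dimethyl-1,2-dioxolan-3-yl]ethan-1-ol
Product: 12 2-[(3R,5S)-5-(2-{[tert-butyl(dimethyl)silyl]oxy}ethyl)-3,5-dimethyl-1,2-dioxolan-3-yl]acetaldehyde
Conditions: TEMPO (cat.), PhI(OAc)2, CH2Cl2, rt
Reagents that add atoms: none
Why: Oxoammonium oxidation of the primary alcohol stops at the aldehyde in anhydrous CH2Cl2 and is non-basic, which avoids β-elimination of the peroxide (the change of descriptor to R is a CIP priority change only).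

**Step 8**
Reactants: 13 1,7-dibromoheptane (threefold excess); 14 1-phenyl-1H-tetrazole-5-thiol
Product: 15 5-[(7-bromoheptyl)sulfanyl]-1-phenyl-1H-tetrazole
Conditions: K2CO3, acetone, rt
Reagents that add atoms: none
Why: SN2 S-alkylation of the thiolate, with excess dibromide suppressing double substitution.

**Step 9**
Reactants: 15 5-[(7-bromoheptyl)sulfanyl]-1-phenyl-1H-tetrazole
Product: 16 triphenyl{7-[(1-phenyl-1H-tetrazol-5-yl)sulfanyl]heptyl}phosphonium bromide
Conditions: PPh3, MeCN, reflux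
Reagents that add atoms: triphenylphosphine, c1ccccc1P(c1ccccc1)c1ccccc1
Why: SN2 quaternisation of the phosphine by the primary bromide.

**Step 10**
Reactants: 12 2-[(3R,5S)-5-(2-{[tert-butyl(dimethyl)silyl]oxy}ethyl)-3,5-dimethyl-1,2-dioxolan-3-yl]acetaldehyde; 16 triphenyl{7-[(1-phenyl-1H-tetrazol-5-yl)sulfanyl]heptyl}phosphonium bromide
Product: 18 5-{[(7Z)-9-[(3S,5S)-5-(2-{[tert-butyl(dimethyl)silyl]oxy}ethyl)-3,5-dimethyl-1,2-dioxolan-3-yl]non-7-en-1-yl]sulfanyl}-1-phenyl-1H-tetrazole, via phosphonium ylide 17 (not isolated)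
Conditions: 16, NaN(SiMe3)2, THF, 0 °C; then 12, −78 °C to rt
Reagents that add atoms: none
Why: Wittig olefination with a non-stabilised ylide at low temperature, where carbonyl addition should outrun enolisation of the β-peroxy aldehyde; the expected Z geometry is immaterial because the alkene is reduced next.

**Step 11**
Reactants: 18 5-{[(7Z)-9-[(3S,5S)-5-(2-{[tert-butyl(dimethyl)silyl]oxy}ethyl)-3,5-dimethyl-1,2-dioxolan-3-yl]non-7-en-1-yl]sulfanyl}-1-phenyl-1H-tetrazole
Product: 19 5-({9-[(3S,5S)-5-(2-{[tert-butyl(dimethyl)silyl]oxy}ethyl)-3,5-dimethyl-1,2-dioxolan-3-yl]nonyl}sulfanyl)-1-phenyl-1H-tetrazole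
Conditions: KO2C–N=N–CO2K, AcOH, MeOH/CH2Cl2, 0 °C to rt, repeated charges
Reagents that add atoms: none
Why: Diimide reduction transfers H2 to the isolated C=C in a concerted syn addition and leaves the O–O bond, thioether and silyl ether untouched, which catalytic hydrogenation would not.

**Step 12**
Reactants: 19 5-({9-[(3S,5S)-5-(2-{[tert-butyl(dimethyl)silyl]oxy}ethyl)-3,5-dimethyl-1,2-dioxolan-3-yl]nonyl}sulfanyl)-1-phenyl-1H-tetrazole
Product: 20 5-({9-[(3S,5S)-5-(2-{[tert-butyl(dimethyl)silyl]oxy}ethyl)-3,5-dimethyl-1,2-dioxolan-3-yl]nonyl}sulfonyl)-1-phenyl-1H-tetrazole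
Conditions: mCPBA (2.5 equiv), NaHCO3, CH2Cl2, 0 °C to rt
Reagents that add atoms: meta-chloroperoxybenzoic acid, OOC(=O)c1cccc(Cl)c1
Why: Peracid oxidation of the sulfide to the sulfone; no alkene is present and the hindered dialkyl peroxide is inert to the peracid.

**Step 13**
Reactants: 20 5-({9-[(3S,5S)-5-(2-{[tert-butyl(dimethyl)silyl]oxy}ethyl)-3,5-dimethyl-1,2-dioxolan-3-yl]nonyl}sulfonyl)-1-phenyl-1H-tetrazole; 21 (2E,4E)-hepta-2,4-dienal
Product: 22 tert-butyl{2-[(3S,5S)-5-[(9E,11E,13E)-hexadeca-9,11,13-trien-1-yl]-3,5-dimethyl-1,2-dioxolan-3-yl]ethoxy}dimethylsilane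
Conditions: KN(SiMe3)2, DME, −60 °C; then 21, −60 °C to rt
Reagents that add atoms: none
Why: Julia–Kocienski olefination (addition of the metalated tetrazolyl sulfone to the dienal, Smiles rearrangement, anti elimination of SO2 and tetrazolone) should form the C9′=C10′ bond E while the E,E geometry of 21 is carried through; the ring carbons bear no acidic hydrogen.

**Step 14**
Reactants: 22 tert-butyl{2-[(3S,5S)-5-[(9E,11E,13E)-hexadeca-9,11,13-trien-1-yl]-3,5-dimethyl-1,2-dioxolan-3-yl]ethoxy}dimethylsilane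
Product: 23 2-[(3S,5S)-5-[(9E,11E,13E)-hexadeca-9,11,13-trien-1-yl]-3,5-dimethyl-1,2-dioxolan-3-yl]ethan-1-ol
Conditions: HF·pyridine, pyridine/THF, 0 °C to rt
Reagents that add atoms: none
Why: Buffered fluoride cleavage of the primary silyl ether, which leaves the peroxide and the triene intact.

**Step 15**
Reactants: 23 2-[(3S,5S)-5-[(9E,11E,13E)-hexadeca-9,11,13-trien-1-yl]-3,5-dimethyl-1,2-dioxolan-3-yl]ethan-1-ol
Product: 25 2-[(3R,5S)-5-[(9E,11E,13E)-hexadeca-9,11,13-trien-1-yl]-3,5-dimethyl-1,2-dioxolan-3-yl]acetic acid, via triene aldehyde 24 (not isolated)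
Conditions: TEMPO (cat.), PhI(OAc)2 (2.2 equiv), MeCN/pH 7 phosphate buffer, 0 °C to rt, dark
Reagents that add atoms: water, O
Why: TEMPO/PhI(OAc)2 oxidation in aqueous acetonitrile passes through the aldehyde hydrate to the acid under near-neutral conditions, and neither quaternary stereocentre can epimerise.

**Compound list**

1 | (R)-mevalonolactone | C[C@@]1(O)CCOC(=O)C1 | starting material
2 | (3R)-3,5-dihydroxy-N-methoxy-N,3-dimethylpentanamide | CON(C)C(=O)C[C@](C)(O)CCO | intermediate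
3 | (3R)-3-hydroxy-5-[methoxy(methyl)amino]-3-methyl-5-oxopentyl 4-methylbenzenesulfonate | CON(C)C(=O)C[C@](C)(O)CCOS(=O)(=O)c1ccc(C)cc1 | intermediate
4 | N-methoxy-N-methyl-2-[(2R)-2-methyloxetan-2-yl]acetamide | CON(C)C(=O)C[C@@]1(C)CCO1 | intermediate
5 | 1-[(2R)-2-methyloxetan-2-yl]propan-2-one | CC(=O)C[C@@]1(C)CCO1 | intermediate
6 | (2R)-2-methyl-2-{[(2S)-2-methyloxiran-2-yl]methyl}oxetane | C[C@@]1(CO1)C[C@@]2(C)CCO2 | intermediate
7 | (2R,2′R)-2,2′-methylenebis(2-methyloxetane) | C[C@@]1(CCO1)C[C@@]2(C)CCO2 | intermediate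
8 | hydrogen peroxide | OO | starting material
9 | (3S)-3-hydroperoxy-3-methyl-4-[(2R)-2-methyloxetan-2-yl]butan-1-ol | OCC[C@@](OO)(C)C[C@@]1(C)CCO1 | intermediate
10 | 2,2′-[(3S,5S)-3,5-dimethyl-1,2-dioxolane-3,5-diyl]di(ethan-1-ol) | OCC[C@@]1(C)C[C@](C)(CCO)OO1 | intermediate
11 | 2-[(3S,5S)-5-(2-{[tert-butyl(dimethyl)silyl]oxy}ethyl)-3,5-dimethyl-1,2-dioxolan-3-yl]ethan-1-ol | OCC[C@@]1(C)C[C@](C)(CCO[Si](C)(C)C(C)(C)C)OO1 | intermediate
12 | 2-[(3R,5S)-5-(2-{[tert-butyl(dimethyl)silyl]oxy}ethyl)-3,5-dimethyl-1,2-dioxolan-3-yl]acetaldehyde | O=CC[C@@]1(C)C[C@](C)(CCO[Si](C)(C)C(C)(C)C)OO1 | intermediate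
13 | 1,7-dibromoheptane | BrCCCCCCCBr | starting material
14 | 1-phenyl-1H-tetrazole-5-thiol | Sc1nnnn1-c1ccccc1 | starting material
15 | 5-[(7-bromoheptyl)sulfanyl]-1-phenyl-1H-tetrazole | BrCCCCCCCSc1nnnn1-c1ccccc1 | intermediate
16 | triphenyl{7-[(1-phenyl-1H-tetrazol-5-yl)sulfanyl]heptyl}phosphonium bromide | [Br-].c1ccccc1[P+](c1ccccc1)(c1ccccc1)CCCCCCCSc1nnnn1-c1ccccc1 | intermediate
17 | triphenyl{7-[(1-phenyl-1H-tetrazol-5-yl)sulfanyl]heptylidene}phosphorane | c1ccccc1P(c1ccccc1)(c1ccccc1)=CCCCCCCSc1nnnn1-c1ccccc1 | intermediate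
18 | 5-{[(7Z)-9-[(3S,5S)-5-(2-{[tert-butyl(dimethyl)silyl]oxy}ethyl)-3,5-dimethyl-1,2-dioxolan-3-yl]non-7-en-1-yl]sulfanyl}-1-phenyl-1H-tetrazole | c1ccccc1-n1nnnc1SCCCCCC/C=C\C[C@@]1(C)C[C@](C)(CCO[Si](C)(C)C(C)(C)C)OO1 | intermediate
19 | 5-({9-[(3S,5S)-5-(2-{[tert-butyl(dimethyl)silyl]oxy}ethyl)-3,5-dimethyl-1,2-dioxolan-3-yl]nonyl}sulfanyl)-1-phenyl-1H-tetrazole | c1ccccc1-n1nnnc1SCCCCCCCCC[C@@]1(C)C[C@](C)(CCO[Si](C)(C)C(C)(C)C)OO1 | intermediate
20 | 5-({9-[(3S,5S)-5-(2-{[tert-butyl(dimethyl)silyl]oxy}ethyl)-3,5-dimethyl-1,2-dioxolan-3-yl]nonyl}sulfonyl)-1-phenyl-1H-tetrazole | c1ccccc1-n1nnnc1S(=O)(=O)CCCCCCCCC[C@@]1(C)C[C@](C)(CCO[Si](C)(C)C(C)(C)C)OO1 | intermediate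
21 | (2E,4E)-hepta-2,4-dienal | CC/C=C/C=C/C=O | starting material
22 | tert-butyl{2-[(3S,5S)-5-[(9E,11E,13E)-hexadeca-9,11,13-trien-1-yl]-3,5-dimethyl-1,2-dioxolan-3-yl]ethoxy}dimethylsilane | CC/C=C/C=C/C=C/CCCCCCCC[C@@]1(C)C[C@](C)(CCO[Si](C)(C)C(C)(C)C)OO1 | intermediate
23 | 2-[(3S,5S)-5-[(9E,11E,13E)-hexadeca-9,11,13-trien-1-yl]-3,5-dimethyl-1,2-dioxolan-3-yl]ethan-1-ol | CC/C=C/C=C/C=C/CCCCCCCC[C@@]1(C)C[C@](C)(CCO)OO1 | intermediate
24 | 2-[(3R,5S)-5-[(9E,11E,13E)-hexadeca-9,11,13-trien-1-yl]-3,5-dimethyl-1,2-dioxolan-3-yl]acetaldehyde | CC/C=C/C=C/C=C/CCCCCCCC[C@@]1(C)C[C@](C)(CC=O)OO1 | intermediate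
25 | 2-[(3R,5S)-5-[(9E,11E,13E)-hexadeca-9,11,13-trien-1-yl]-3,5-dimethyl-1,2-dioxolan-3-yl]acetic acid | CC/C=C/C=C/C=C/CCCCCCCC[C@@]1(C)C[C@](C)(CC(=O)O)OO1 | target

**Step count.** Total: 15 steps. Longest linear sequence: 13 steps (steps 1–7 and 10–15, from 1).

**Steps most likely to fail**

Step 5. What may go wrong: after the first perhydrolysis the liberated hydroxyethyl oxygen, or a second molecule of H2O2, captures the second oxetane instead of the OOH group, or partial ionisation erodes the inversion. The fallback separates the two C–O bond formations and lets a ketone capture the hydroperoxide; it sets out from ketone 5 and returns at 11. Perhydrolysis of the oxetane of 5 (H2O2, TMSOTf, Et2O) with inversion gives a hydroperoxy ketone that closes at once, again through the O–C3 bond, to the peroxyhemiketal (5S)-5-(2-hydroxyethyl)-3,5-dimethyl-1,2-dioxolan-3-ol F1. Silylation of the primary hydroxyl (TBSCl, imidazole) gives (5S)-5-(2-{[tert-butyl(dimethyl)silyl]oxy}ethyl)-3,5-dimethyl-1,2-dioxolan-3-ol F2, and acetylation (Ac2O, Et3N, DMAP) gives the 3-acetoxy-1,2-dioxolane (5S)-5-(2-{[tert-butyl(dimethyl)silyl]oxy}ethyl)-3,5-dimethyl-1,2-dioxolan-3-yl acetate F3. Ionisation with TiCl4 to the peroxycarbenium ion and capture by 1-(ethylsulfanyl)-1-(trimethylsilyloxy)ethene should give, after separation from its C3 epimer, S-ethyl 2-[(3R,5S)-5-(2-{[tert-butyl(dimethyl)silyl]oxy}ethyl)-3,5-dimethyl-1,2-dioxolan-3-yl]ethanethioate F4. LiBH4 reduction of the thioester gives 11.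

Step 4. What may go wrong: under the basic, prolonged ylide conditions the ketone enolises and the strained oxetane in the β-position is opened by elimination, or catalyst control over the new centre is incomplete. The fallback changes the order of ring construction so that the ylide meets a ketone with an unstrained β-silyloxy group; it sets out from diol 2 and returns at 7. Protection with tBu2Si(OTf)2 and 2,6-lutidine gives 2-[(4R)-2,2-di-tert-butyl-4-methyl-1,3,2-dioxasilinan-4-yl]-N-methoxy-N-methylacetamide F5, and MeMgBr gives 1-[(4R)-2,2-di-tert-butyl-4-methyl-1,3,2-dioxasilinan-4-yl]propan-2-one F6. The two-stage asymmetric ylide addition of step 4 gives (4R)-2,2-di-tert-butyl-4-methyl-4-{[(2R)-2-methyloxetan-2-yl]methyl}-1,3,2-dioxasilinane F7. Bu4NF releases (3R)-3-methyl-4-[(2R)-2-methyloxetan-2-yl]butane-1,3-diol F8, whose primary monotosylate (3R)-3-hydroxy-3-methyl-4-[(2R)-2-methyloxetan-2-yl]butyl 4-methylbenzenesulfonate F9 is closed with KOtBu as in step 2 to give 7.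

Step 15. What may go wrong: oxidative degradation or E/Z isomerisation of the conjugated triene by the oxoammonium/hypervalent iodine system during the slow aldehyde-to-acid stage. The fallback moves the oxidation ahead of triene formation; it sets out from sulfone 20 and returns at 25. HF·pyridine gives 2-[(3S,5S)-3,5-dimethyl-5-{9-[(1-phenyl-1H-tetrazol-5-yl)sulfonyl]nonyl}-1,2-dioxolan-3-yl]ethan-1-ol F10. TEMPO/PhI(OAc)2 in aqueous MeCN, with no alkene present, gives via 2-[(3R,5S)-3,5-dimethyl-5-{9-[(1-phenyl-1H-tetrazol-5-yl)sulfonyl]nonyl}-1,2-dioxolan-3-yl]acetaldehyde F11 the acid 2-[(3R,5S)-3,5-dimethyl-5-{9-[(1-phenyl-1H-tetrazol-5-yl)sulfonyl]nonyl}-1,2-dioxolan-3-yl]acetic acid F12. Julia–Kocienski olefination of the carboxylate/sulfonyl dianion of F12 (KN(SiMe3)2, 2.2 equiv, DME, −60 °C) with 21 gives 25 directly.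

**Further compounds**

F1 | step 5 | (5S)-5-(2-hydroxyethyl)-3,5-dimethyl-1,2-dioxolan-3-ol | CC1(O)C[C@](C)(CCO)OO1
F2 | step 5 | (5S)-5-(2-{[tert-butyl(dimethyl)silyl]oxy}ethyl)-3,5-dimethyl-1,2-dioxolan-3-ol | CC1(O)C[C@](C)(CCO[Si](C)(C)C(C)(C)C)OO1
F3 | step 5 | (5S)-5-(2-{[tert-butyl(dimethyl)silyl]oxy}ethyl)-3,5-dimethyl-1,2-dioxolan-3-yl acetate | CC(=O)OC1(C)C[C@](C)(CCO[Si](C)(C)C(C)(C)C)OO1
F4 | step 5 | S-ethyl 2-[(3R,5S)-5-(2-{[tert-butyl(dimethyl)silyl]oxy}ethyl)-3,5-dimethyl-1,2-dioxolan-3-yl]ethanethioate | CCSC(=O)C[C@@]1(C)C[C@](C)(CCO[Si](C)(C)C(C)(C)C)OO1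
F5 | step 4 | 2-[(4R)-2,2-di-tert-butyl-4-methyl-1,3,2-dioxasilinan-4-yl]-N-methoxy-N-methylacetamide | CON(C)C(=O)C[C@@]1(C)CCO[Si](C(C)(C)C)(C(C)(C)C)O1
F6 | step 4 | 1-[(4R)-2,2-di-tert-butyl-4-methyl-1,3,2-dioxasilinan-4-yl]propan-2-one | CC(=O)C[C@@]1(C)CCO[Si](C(C)(C)C)(C(C)(C)C)O1
F7 | step 4 | (4R)-2,2-di-tert-butyl-4-methyl-4-{[(2R)-2-methyloxetan-2-yl]methyl}-1,3,2-dioxasilinane | C[C@@]1(CCO1)C[C@@]2(C)CCO[Si](C(C)(C)C)(C(C)(C)C)O2
F8 | step 4 | (3R)-3-methyl-4-[(2R)-2-methyloxetan-2-yl]butane-1,3-diol | C[C@@]1(CCO1)C[C@](C)(O)CCO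
F9 | step 4 | (3R)-3-hydroxy-3-methyl-4-[(2R)-2-methyloxetan-2-yl]butyl 4-methylbenzenesulfonate | C[C@@]1(CCO1)C[C@](C)(O)CCOS(=O)(=O)c1ccc(C)cc1
F10 | step 15 | 2-[(3S,5S)-3,5-dimethyl-5-{9-[(1-phenyl-1H-tetrazol-5-yl)sulfonyl]nonyl}-1,2-dioxolan-3-yl]ethan-1-ol | c1ccccc1-n1nnnc1S(=O)(=O)CCCCCCCCC[C@@]1(C)C[C@](C)(CCO)OO1
F11 | step 15 | 2-[(3R,5S)-3,5-dimethyl-5-{9-[(1-phenyl-1H-tetrazol-5-yl)sulfonyl]nonyl}-1,2-dioxolan-3-yl]acetaldehyde | c1ccccc1-n1nnnc1S(=O)(=O)CCCCCCCCC[C@@]1(C)C[C@](C)(CC=O)OO1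
F12 | step 15 | 2-[(3R,5S)-3,5-dimethyl-5-{9-[(1-phenyl-1H-tetrazol-5-yl)sulfonyl]nonyl}-1,2-dioxolan-3-yl]acetic acid | c1ccccc1-n1nnnc1S(=O)(=O)CCCCCCCCC[C@@]1(C)C[C@](C)(CC(=O)O)OO1
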